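**Strategy.** Everything rests on cutting the cyclohexenone ring (C1, C10–C14; briarane numbering) at C1–C14 and C11–C12. Both bonds are made in one flask on a γ-butyrolactone template that ties C2 to the C9 oxygen. An ortho-ester Claisen rearrangement of a 1-silylallyl ketene acetal delivers C14 to C1, anti to the ethynyl group on C10. PtCl2 then drives the new allylsilane onto that alkyne (6-exo-dig), giving the ring with C13=C14 and an exocyclic C11=C20 methylene. The precursor is a mixed cyclic ortho ester of a 3-methyl-4-ethynyl butanolide. Hydration, NHK coupling with a Sharpless-derived vinyl epoxide, Reformatsky addition, chlorolactonisation and ring-closing metathesis complete the target.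

Key step: step 6

Remark: briarane numbering is used for all intermediates. Stereocentres that are erased or corrected later (C1 in 4–9, C2 in 9, C14 in 11, C8 in 24, C17 in 28–30) are drawn unspecified or as the expected major isomer.

Step 1
Reactants: 1 (S)-5-(hydroxymethyl)furan-2(5H)-one
Product: 2 (S)-5-[(tert-butyldiphenylsilyloxy)methyl]furan-2(5H)-one
Conditions: TBDPSCl, imidazole, CH2Cl2, 0 to 23 °C
Reagents that add atoms: tert-butyl(chloro)diphenylsilane, CC(C)(C)[Si](Cl)(c1ccccc1)c1ccccc1
Why: Standard silylation of the primary alcohol (the future C8 oxygen) leaves the C9 stereocentre of the chiral-pool butenolide untouched.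

Step 2
Reactants: 2 (S)-5-[(tert-butyldiphenylsilyloxy)methyl]furan-2(5H)-one
Product: 4 (3S,4S,5S)-5-[(tert-butyldiphenylsilyloxy)methyl]-3-methyl-4-vinyldihydrofuran-2(3H)-one, via magnesium enolate 3 (not isolated)
Conditions: CH2=CHMgBr, CuBr·SMe2 (10 mol %), THF, −78 °C; then MeI, HMPA, −78 to −20 °C
Reagents that add atoms: vinylmagnesium bromide, C=C[Mg]Br; iodomethane, CI
Why: Copper-catalysed conjugate addition occurs anti to the bulky C9 silyloxymethyl group and sets C10, and the enolate is methylated trans to the new vinyl group (three-component coupling on a butenolide; the C1 centre is erased later).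

Step 3
Reactants: 4 (3S,4S,5S)-3-methyl-4-vinyl lactone
Product: 5 4-formyl lactone (3,4-trans-4,5-trans; C11 aldehyde)
Conditions: OsO4 (2 mol %), NaIO4, 2,6-lutidine, dioxane/H2O, 23 °C
Reagents that add atoms: sodium periodate, [Na+].[O-]I(=O)(=O)=O
Why: Lemieux–Johnson cleavage of the only olefin gives the aldehyde, and the C10 centre stays in the thermodynamically preferred trans arrangement on the lactone.

Step 4
Reactants: 5 4-formyl lactone
Product: 6 4-ethynyl lactone (3,4-trans-4,5-trans; C11≡C20)
Conditions: dimethyl (1-diazo-2-oxopropyl)phosphonate, K2CO3, MeOH, 0 to 23 °C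
Reagents that add atoms: dimethyl (1-diazo-2-oxopropyl)phosphonate, COP(=O)(OC)C(=[N+]=[N-])C(C)=O
Why: Ohira–Bestmann (Seyferth–Gilbert) homologation under mild carbonate conditions; any epimerisation at C10 returns the favoured 4,5-trans lactone.

Step 5
Reactants: 6 4-ethynyl lactone; 7 (E)-3-(trimethylsilyl)prop-2-en-1-ol
Product: 9 cyclic mixed ortho ester (2-ethoxy-2-[(E)-3-(trimethylsilyl)allyloxy]tetrahydrofuran of 6), via lactonium salt 8 (not isolated)
Conditions: Et3O·BF4, CH2Cl2, 23 °C; then NaOCH2CH=CHSiMe3 (from 7 and NaH), THF, −78 to 0 °C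
Reagents that add atoms: triethyloxonium tetrafluoroborate, CC[O+](CC)CC.F[B-](F)(F)F
Why: Meerwein O-ethylation of the lactone carbonyl and capture of the dioxocarbenium ion by the alkoxide give the ortho ester (Meerwein ortho-ester synthesis) without touching C9 or C10.

Step 6
Reactants: 9 cyclic mixed ortho ester
Product: 12 trans-fused bicyclic diene lactone (C13=C14 ring olefin, exocyclic C11=C20), via ketene acetal 10 (not isolated), via silylallyl lactone 11 (not isolated)
Conditions: 2,4,6-Me3C6H2CO2H (10 mol %), toluene, 110 °C; then PtCl2 (5 mol %), MeOH (10 equiv), 65 °C, same flask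
Reagents that add atoms: none
Why: Acid-catalysed loss of ethanol gives the allyl ketene acetal 10, whose chair-like [3,3] shift (Johnson ortho-ester Claisen rearrangement, known for lactone ortho esters) forms C1–C14 and places silicon on C14 in lactone 11; PtCl2 then activates the C11≡C20 alkyne, the allylsilane terminus C12 attacks C11 in anti-SE2′ fashion, the β-silyl cation at C13 loses silicon to methanol and protodeplatination leaves the exocyclic methylene (closest precedent: platinum-catalysed allylsilane–alkyne carbocyclisation). The only ring closed is the carbocycle C1–C14–C13–C12–C11–C10, by a 6-exo-dig attack in which the nucleophilic olefin ends as the endocyclic C13=C14 bond, trans-fused to the butanolide. The new stereocentre C1 is set in the Claisen step by the five-membered template, the allyl unit being delivered to the face of the ketene acetal opposite the ethynyl group on the adjacent C10, as in alkylations of 3,4-trans-disubstituted butanolide enolates. C9 and C10 are carried unchanged, C11 stays sp2 and the C14 silyl centre is destroyed. The step needs face selectivity at C1 (given by the C10 substituent, although C9 carries its group on the attacked face), exo attack at the terminal alkyne, and six- over five-membered closure, which the β-silicon effect secures by making C12 and not C13 the nucleophilic carbon.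

Step 7
Reactants: 12 bicyclic diene lactone
Product: 13 bicyclic lactone with the C11 tertiary alcohol (11-OH trans to the C9 branch)
Conditions: Mn(dpm)3 (5 mol %), PhSiH3, O2 (1 atm), i-PrOH/CH2Cl2, 0 to 23 °C
Reagents that add atoms: dioxygen, O=O
Why: Mukaiyama hydration by hydrogen-atom transfer is Markovnikov and selective for the 1,1-disubstituted olefin, and O2 should trap the tertiary C11 radical on the face away from the axial C1 methyl and the C9 branch.

Step 8
Reactants: 13 hydroxy lactone
Product: 14 hydroxy vinyl ketone (C2 ketone, free 9-OH and 11-OH)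
Conditions: CH2=CHMgBr (3 equiv), THF, −78 to −30 °C; aq NH4Cl
Reagents that add atoms: vinylmagnesium bromide, C=C[Mg]Br
Why: Mono-addition of the Grignard reagent to the hindered lactone stops at the cyclic hemiketal alkoxide at low temperature and opens to the enone on work-up, with no stereocentre affected.

Step 9
Reactants: 14 hydroxy vinyl ketone
Product: 15 (2S)-triol (allylic 2-OH, 9-OH, 11-OH)
Conditions: (R)-2-methyl-CBS-oxazaborolidine (20 mol %), catecholborane (4 equiv), toluene, −78 °C; MeOH quench
Reagents that add atoms: none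
Why: Corey–Bakshi–Shibata reduction under catalyst control, with the quaternary C1 as the large and the vinyl as the small ketone substituent, should give the 2S carbinol by 1,2-reduction.

Step 10
Reactants: 15 (2S)-triol
Product: 16 2,9-diacetate (11-OH free)
Conditions: Ac2O, pyridine, DMAP (5 mol %), CH2Cl2, 0 to 23 °C
Reagents that add atoms: acetic anhydride, CC(=O)OC(C)=O
Why: Acylation takes the two secondary alcohols and leaves the hindered tertiary 11-OH, installing both acetates of the target.

Step 11
Reactants: 16 2,9-diacetate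
Product: 17 primary alcohol at C8
Conditions: HF·pyridine, pyridine, THF, 0 °C
Reagents that add atoms: none
Why: Buffered fluoride desilylation of the primary silyl ether tolerates the acetates; it is kept cold to suppress 9→8 acetyl migration.

Step 12
Reactants: 17 primary alcohol
Product: 18 C8 aldehyde
Conditions: Dess–Martin periodinane, NaHCO3, CH2Cl2, 0 to 23 °C
Reagents that add atoms: none
Why: Dess–Martin oxidation of the primary alcohol proceeds under buffered conditions without epimerising the α-acetoxy centre C9.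

Step 13
Reactants: 19 2-methyl-2-vinyloxirane (racemic)
Product: 20 2-methylenebut-3-en-1-ol
Conditions: LDA, Et2O, −78 to 23 °C; aq NH4Cl
Reagents that add atoms: none
Why: Base-induced isomerisation of an epoxide to an allylic alcohol by syn β-elimination from the methyl group.

Step 14
Reactants: 20 2-methylenebut-3-en-1-ol
Product: 21 (S)-(2-vinyloxiran-2-yl)methanol
Conditions: Ti(O-i-Pr)4 (10 mol %), L-(+)-diethyl tartrate (12 mol %), t-BuOOH, 4 Å MS, CH2Cl2, −25 °C
Reagents that add atoms: tert-butyl hydroperoxide, CC(C)(C)OO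
Why: Sharpless asymmetric epoxidation epoxidises only the hydroxyl-bearing 1,1-disubstituted olefin and sets the C5 centre with the same facial sense that gives 2S epoxy alcohols from other allylic alcohols with L-(+)-tartrate.

Step 15
Reactants: 21 (S)-epoxy alcohol
Product: 22 (R)-2-vinyloxirane-2-carbaldehyde
Conditions: Dess–Martin periodinane, NaHCO3, CH2Cl2, 0 °C (solution used directly)
Reagents that add atoms: none
Why: Dess–Martin oxidation; the aldehyde has no α-hydrogen and cannot racemise (same spatial arrangement, descriptor changes by priority).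

Step 16
Reactants: 22 (R)-epoxy aldehyde
Product: 23 (S,E)-2-(2-iodovinyl)-2-vinyloxirane
Conditions: CHI3, CrCl2, THF, 0 to 23 °C
Reagents that add atoms: iodoform, IC(I)I
Why: Takai olefination converts the aldehyde into the E-vinyl iodide (C6=C7) and leaves the epoxide intact.

Step 17
Reactants: 18 C8 aldehyde; 23 (S,E)-vinyl iodide
Product: 24 allylic alcohol (C7–C8 bond, C8 epimers)
Conditions: CrCl2 (6 equiv), NiCl2 (2 mol %), DMSO/THF, 23 °C
Reagents that add atoms: none
Why: Nozaki–Hiyama–Kishi coupling is selective for the aldehyde and tolerates acetates, the epoxide and the free tertiary alcohol; the C8 configuration is irrelevant because it is oxidised next.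

Step 18
Reactants: 24 allylic alcohol
Product: 25 (E)-enone (C8 ketone)
Conditions: Dess–Martin periodinane, NaHCO3, CH2Cl2, 0 to 23 °C
Reagents that add atoms: none
Why: Dess–Martin oxidation of the secondary allylic alcohol gives the α-acetoxy enone without isomerising the E olefin.

Step 19
Reactants: 26 2-bromopropanoic acid
Product: 27 trimethylsilyl 2-bromopropanoate
Conditions: Me3SiCl, Et3N, Et2O, 0 to 23 °C
Reagents that add atoms: chlorotrimethylsilane, C[Si](C)(C)Cl
Why: Silylation of the acid gives a Reformatsky donor whose ester is cleaved on aqueous work-up.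

Step 20
Reactants: 25 (E)-enone; 27 trimethylsilyl 2-bromopropanoate
Product: 29 (8R)-β-hydroxy acid (C17 epimers), via silyl ester 28 (not isolated)
Conditions: Zn dust (activated), THF, 0 to 23 °C; aq NH4Cl work-up
Reagents that add atoms: none
Why: The Reformatsky zinc enolate adds 1,2 to the ketone (C6 is shielded by the quaternary C5) anti to the 9-acetoxy group (polar Felkin–Anh control), which sets C8; C17 is not controlled here and the silyl ester hydrolyses on work-up.

Step 21
Reactants: 29 β-hydroxy acid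
Product: 30 chlorolactone (6R,7R,8R; C17 epimers)
Conditions: N-chlorosuccinimide, Ph3P=S (10 mol %), CH2Cl2, −20 to 0 °C
Reagents that add atoms: N-chlorosuccinimide, O=C1CCC(=O)N1Cl
Why: Chlorolactonisation by anti addition of Cl and carboxylate across the E-C6=C7 olefin (5-exo) fixes the C6/C7 relationship, and the C6 arm should end trans to the bulky C9 branch and cis to 8-OH, as in halolactonisations of 3-hydroxy-4-alkenoic acids.

Step 22
Reactants: 30 chlorolactone (C17 epimers)
Product: 31 (17R)-chlorolactone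
Conditions: DBU (0.3 equiv), toluene, 40 °C
Reagents that add atoms: none
Why: Base-mediated epimerisation α to the lactone carbonyl should converge on the more stable isomer, with the C17 methyl trans to the C9 branch (cis to 8-OH).

Step 23
Reactants: 31 (17R)-chlorolactone
Product: 32 enone (C12 ketone, 11-hydroxy-12-oxo-13-ene)
Conditions: Rh2(cap)4 (1 mol %), t-BuOOH (70 % aq, 5 equiv), ClCH2CH2Cl, 40 °C
Reagents that add atoms: tert-butyl hydroperoxide, CC(C)(C)OO
Why: Dirhodium caprolactamate-catalysed allylic oxidation attacks C12, the only unhindered allylic methylene; C2–H is deactivated by its acetate.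

Step 24
Reactants: 32 diene enone
Product: 33 CNP0294646.1 (target)
Conditions: second-generation Grubbs catalyst, RuCl2(=CHPh)(H2IMes)(PCy3) (10 mol %), toluene (1 mM), 80 °C
Reagents that add atoms: none
Why: Ring-closing metathesis of the two terminal vinyl groups closes the ten-membered ring at C3=C4, and reversible metathesis should favour the Z olefin because a cis olefin is the less strained in a ten-membered ring; the electron-poor C13=C14 is inert.

**Compound list**

1 | (S)-5-(hydroxymethyl)furan-2(5H)-one | O=C1C=C[C@@H](CO)O1 | starting material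
2 | (S)-5-[(tert-butyldiphenylsilyloxy)methyl]furan-2(5H)-one | O=C1C=C[C@@H](CO[Si](c2ccccc2)(c2ccccc2)C(C)(C)C)O1 | intermediate
3 | bromomagnesium enolate of the 4-vinyl lactone | Br[Mg]OC1=C[C@H](C=C)[C@@H](CO[Si](c2ccccc2)(c2ccccc2)C(C)(C)C)O1 | intermediate
4 | (3S,4S,5S)-5-[(tert-butyldiphenylsilyloxy)methyl]-3-methyl-4-vinyldihydrofuran-2(3H)-one | CC(C)(C)[Si](c1ccccc1)(c1ccccc1)OC[C@H]1OC(=O)[C@@H](C)[C@@H]1C=C | intermediate
5 | 4-formyl lactone (3,4-trans-4,5-trans) | CC(C)(C)[Si](c1ccccc1)(c1ccccc1)OC[C@H]1OC(=O)[C@@H](C)[C@@H]1C=O | intermediate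
6 | 4-ethynyl lactone (3,4-trans-4,5-trans) | CC(C)(C)[Si](c1ccccc1)(c1ccccc1)OC[C@H]1OC(=O)[C@@H](C)[C@@H]1C#C | intermediate
7 | (E)-3-(trimethylsilyl)prop-2-en-1-ol | OC/C=C/[Si](C)(C)C | starting material
8 | O-ethyl lactonium tetrafluoroborate of 6 | CC(C)(C)[Si](c1ccccc1)(c1ccccc1)OC[C@H]1OC(=[O+]CC)[C@@H](C)[C@@H]1C#C.F[B-](F)(F)F | intermediate
9 | cyclic mixed ortho ester (2-ethoxy-2-[(E)-3-(trimethylsilyl)allyloxy]) | CC(C)(C)[Si](c1ccccc1)(c1ccccc1)OC[C@H]1OC(OCC)(OC/C=C/[Si](C)(C)C)[C@@H](C)[C@@H]1C#C | intermediate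
10 | allyl ketene acetal (2-[(E)-3-(trimethylsilyl)allyloxy]-4,5-dihydrofuran) | CC(C)(C)[Si](c1ccccc1)(c1ccccc1)OC[C@H]1OC(OC/C=C/[Si](C)(C)C)=C(C)[C@@H]1C#C | intermediate
11 | 3-methyl-3-[1-(trimethylsilyl)allyl]-4-ethynyl lactone (C1 quaternary, allyl trans to ethynyl) | CC(C)(C)[Si](c1ccccc1)(c1ccccc1)OC[C@H]1OC(=O)[C@@](C)(C(C=C)[Si](C)(C)C)[C@@H]1C#C | intermediate
12 | trans-fused bicyclic diene lactone (C13=C14, exocyclic C11=C20) | CC(C)(C)[Si](c1ccccc1)(c1ccccc1)OC[C@H]1OC(=O)[C@@]2(C)C=CCC(=C)[C@H]12 | intermediate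
13 | bicyclic lactone with C11 tertiary alcohol | CC(C)(C)[Si](c1ccccc1)(c1ccccc1)OC[C@H]1OC(=O)[C@@]2(C)C=CC[C@@](C)(O)[C@H]12 | intermediate
14 | hydroxy vinyl ketone (C2 ketone) | CC(C)(C)[Si](c1ccccc1)(c1ccccc1)OC[C@@H](O)[C@H]1[C@](C)(O)CC=C[C@]1(C)C(=O)C=C | intermediate
15 | (2S)-triol | CC(C)(C)[Si](c1ccccc1)(c1ccccc1)OC[C@@H](O)[C@H]1[C@](C)(O)CC=C[C@]1(C)[C@@H](O)C=C | intermediate
16 | 2,9-diacetate, C8 silyl ether | CC(C)(C)[Si](c1ccccc1)(c1ccccc1)OC[C@@H](OC(C)=O)[C@H]1[C@](C)(O)CC=C[C@]1(C)[C@@H](OC(C)=O)C=C | intermediate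
17 | 2,9-diacetate, C8 primary alcohol | OC[C@@H](OC(C)=O)[C@H]1[C@](C)(O)CC=C[C@]1(C)[C@@H](OC(C)=O)C=C | intermediate
18 | 2,9-diacetate, C8 aldehyde | O=C[C@@H](OC(C)=O)[C@H]1[C@](C)(O)CC=C[C@]1(C)[C@@H](OC(C)=O)C=C | intermediate
19 | 2-methyl-2-vinyloxirane | CC1(C=C)CO1 | starting material
20 | 2-methylenebut-3-en-1-ol | OCC(=C)C=C | intermediate
21 | (S)-(2-vinyloxiran-2-yl)methanol | OC[C@@]1(C=C)CO1 | intermediate
22 | (R)-2-vinyloxirane-2-carbaldehyde | O=C[C@@]1(C=C)CO1 | intermediate
23 | (S,E)-2-(2-iodovinyl)-2-vinyloxirane | I/C=C/[C@@]1(C=C)CO1 | intermediate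
24 | coupled allylic alcohol (C8 epimers) | OC(/C=C/[C@@]2(C=C)CO2)[C@@H](OC(C)=O)[C@H]1[C@](C)(O)CC=C[C@]1(C)[C@@H](OC(C)=O)C=C | intermediate
25 | (E)-enone (C8 ketone) | O=C(/C=C/[C@@]2(C=C)CO2)[C@@H](OC(C)=O)[C@H]1[C@](C)(O)CC=C[C@]1(C)[C@@H](OC(C)=O)C=C | intermediate
26 | 2-bromopropanoic acid | CC(Br)C(=O)O | starting material
27 | trimethylsilyl 2-bromopropanoate | CC(Br)C(=O)O[Si](C)(C)C | intermediate
28 | trimethylsilyl ester of the (8R)-β-hydroxy acid | CC(C(=O)O[Si](C)(C)C)[C@](O)(/C=C/[C@@]2(C=C)CO2)[C@@H](OC(C)=O)[C@H]1[C@](C)(O)CC=C[C@]1(C)[C@@H](OC(C)=O)C=C | intermediate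
29 | (8R)-β-hydroxy acid (C17 epimers) | CC(C(=O)O)[C@](O)(/C=C/[C@@]2(C=C)CO2)[C@@H](OC(C)=O)[C@H]1[C@](C)(O)CC=C[C@]1(C)[C@@H](OC(C)=O)C=C | intermediate
30 | chlorolactone (6R,7R,8R; C17 epimers) | C=C[C@@]2(CO2)[C@H](Cl)[C@@H]2OC(=O)C(C)[C@@]2(O)[C@@H](OC(C)=O)[C@@H]2[C@@](C)([C@@H](OC(C)=O)C=C)C=CC[C@@]2(C)O | intermediate
31 | (17R)-chlorolactone | C=C[C@@]2(CO2)[C@H](Cl)[C@@H]2OC(=O)[C@H](C)[C@@]2(O)[C@@H](OC(C)=O)[C@@H]2[C@@](C)([C@@H](OC(C)=O)C=C)C=CC[C@@]2(C)O | intermediate
32 | diene enone (C12 ketone) | C=C[C@@]2(CO2)[C@H](Cl)[C@@H]2OC(=O)[C@H](C)[C@@]2(O)[C@@H](OC(C)=O)[C@@H]2[C@@](C)([C@@H](OC(C)=O)C=C)C=CC(=O)[C@@]2(C)O | intermediate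
33 | CNP0294646.1 | CC(=O)O[C@H]1/C=C\[C@@]2(CO2)[C@H](Cl)[C@@H]2OC(=O)[C@H](C)[C@@]2(O)[C@@H](OC(C)=O)[C@@H]2[C@]1(C)C=CC(=O)[C@@]2(C)O | target

Total step count: 24. Longest linear sequence: 19 steps (steps 1–12, 17, 18, 20–24).

**Steps most likely to fail**

1. Step 6. The allyl unit may be delivered to the wrong face of the ketene acetal because the ethynyl group is a small director. The platinum-activated alkyne may also add alcohol, or close a five-membered ring, before the allylsilane attacks. Fallback: the ring is built stepwise by other bond-forming reactions, setting out from 6. Markovnikov carboindation of the alkyne (allyl bromide, In powder, THF, 70 °C) gives the 4-(penta-1,4-dien-2-yl) lactone F1. Palladium-catalysed α-vinylation of its lithium enolate (LiN(SiMe3)2, vinyl bromide, Pd2(dba)3, P(t-Bu)3, toluene), trans to the now larger C10 group, gives the 3-methyl-3-vinyl lactone F2. Ring-closing metathesis of the C1 vinyl and the allyl terminus (second-generation Grubbs catalyst, CH2Cl2, 40 °C) forms C13=C14 and returns to the route at 12.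

2. Step 24. The two hindered vinyl groups may oligomerise instead of closing the ring, or the E olefin may form, once the chain is stiffened by the lactone and chloride. Fallback: the ring is closed before the lactone is annulated, and the lactone is then built across the ring, setting out from 25. Ring-closing metathesis of the flexible trienone gives the ten-membered 3Z,6E-dienone F3. Reformatsky addition of 27 (Zn, THF) gives, through its trimethylsilyl ester F4, the macrocyclic hydroxy acid F5. Transannular chlorolactonisation (N-chlorosuccinimide) gives the chlorolactone F6, and DBU equilibration gives the 17R lactone F7. Allylic oxidation under the conditions of step 23 returns to the route at 33.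

3. Step 21. The chloronium ion may form on the wrong olefin face, chlorine may add to the C13=C14 olefin, or the carboxylate may open at C6. Fallback: chlorine and the lactone oxygen are brought in by epoxide chemistry, setting out from 25. Reformatsky addition of methyl 2-bromopropanoate (Zn, THF) gives the β-hydroxy methyl ester F8. Hydroxyl-directed epoxidation of the C6=C7 olefin (VO(acac)2, t-BuOOH, CH2Cl2) gives the epoxy alcohol F9. Ti(O-i-Pr)4-mediated opening with Et2NH2Cl at C6, the carbon remote from the carbinol, with inversion gives the chlorohydrin ester F10. F10 lactonises through its 7-OH (PPTS, CH2Cl2) and returns to the route at 30.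

**Further compounds**

F1 | step 6 | 3-methyl-4-(penta-1,4-dien-2-yl) lactone | CC(C)(C)[Si](c1ccccc1)(c1ccccc1)OC[C@H]1OC(=O)[C@@H](C)[C@@H]1C(=C)CC=C
F2 | step 6 | 3-methyl-3-vinyl-4-(penta-1,4-dien-2-yl) lactone | CC(C)(C)[Si](c1ccccc1)(c1ccccc1)OC[C@H]1OC(=O)[C@@](C)(C=C)[C@@H]1C(=C)CC=C
F3 | step 24 | ten-membered 3Z,6E-dienone (C8 ketone) | CC(=O)O[C@H]1/C=C\[C@@]2(CO2)/C=C/C(=O)[C@@H](OC(C)=O)[C@@H]2[C@]1(C)C=CC[C@@]2(C)O
F4 | step 24 | trimethylsilyl ester of the macrocyclic hydroxy acid | CC(=O)O[C@H]1/C=C\[C@@]2(CO2)/C=C/[C@@](O)(C(C)C(=O)O[Si](C)(C)C)[C@@H](OC(C)=O)[C@@H]2[C@]1(C)C=CC[C@@]2(C)O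
F5 | step 24 | macrocyclic β-hydroxy acid (C17 epimers) | CC(=O)O[C@H]1/C=C\[C@@]2(CO2)/C=C/[C@@](O)(C(C)C(=O)O)[C@@H](OC(C)=O)[C@@H]2[C@]1(C)C=CC[C@@]2(C)O
F6 | step 24 | macrocyclic chlorolactone (C17 epimers, C12 methylene) | CC(=O)O[C@H]1/C=C\[C@@]2(CO2)[C@H](Cl)[C@@H]2OC(=O)C(C)[C@@]2(O)[C@@H](OC(C)=O)[C@@H]2[C@]1(C)C=CC[C@@]2(C)O
F7 | step 24 | 12-deoxo target (17R chlorolactone) | CC(=O)O[C@H]1/C=C\[C@@]2(CO2)[C@H](Cl)[C@@H]2OC(=O)[C@H](C)[C@@]2(O)[C@@H](OC(C)=O)[C@@H]2[C@]1(C)C=CC[C@@]2(C)O
F8 | step 21 | β-hydroxy methyl ester | CC(C(=O)OC)[C@](O)(/C=C/[C@@]2(C=C)CO2)[C@@H](OC(C)=O)[C@H]1[C@](C)(O)CC=C[C@]1(C)[C@@H](OC(C)=O)C=C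
F9 | step 21 | 6,7-epoxy methyl ester | CC(C(=O)OC)[C@](O)([C@H]3O[C@@H]3[C@@]2(C=C)CO2)[C@@H](OC(C)=O)[C@H]1[C@](C)(O)CC=C[C@]1(C)[C@@H](OC(C)=O)C=C
F10 | step 21 | 6-chloro-7-hydroxy methyl ester | CC(C(=O)OC)[C@](O)([C@@H](O)[C@@H](Cl)[C@@]2(C=C)CO2)[C@@H](OC(C)=O)[C@H]1[C@](C)(O)CC=C[C@]1(C)[C@@H](OC(C)=O)C=C
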